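The benzene ring (ring A) of the chromene is disconnected at C5–C6, C7–C8 and C4a–C5. Its oxygen atoms at C5, C7 and C8a alternate with carbon or hydrogen at C6, C8 and C4a, the pattern that a vinylketene and an ynol ether assemble without regiochemical ambiguity. In one operation a light-induced Wolff rearrangement, a ketene–alkyne [2+2] cycloaddition, a four-electron ring opening and a six-electron ring closure build the hexasubstituted ring with C5–OH free and C7–O silylated. The precursors are a dihydropyranone carrying a diazoacetyl group on its enol-ether carbon, which supplies O1, C2–C4, C4a, C5, C8 and C8a, and a siloxyalkyne (C6, C7) bearing a 3-phenylisoxazole as the masked 1,3-diketone.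

Key step: step 3

Remark: acid 1 is taken as a catalogue compound (the parent acid of the repellent butopyronoxyl), and the target is drawn as its diketo form although it should exist mainly as the chelated enol tautomer.

Step 1
Reactants: 1 2,2-dimethyl-4-oxo-3,4-dihydro-2H-pyran-6-carboxylic acid
Product: 3 6-(2-diazoacetyl)-2,2-dimethyl-2,3-dihydro-4H-pyran-4-one, via mixed carbonic anhydride 2 (not isolated)
Conditions: i-BuOCOCl, Et3N, THF, −15 °C; then CH2N2, Et2O, −15 → 0 °C
Reagents that add atoms: diazomethane, C=[N+]=[N-]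
Why: Acylation of diazomethane by a mixed carbonic anhydride (the first stage of an Arndt–Eistert sequence) should give the diazoketone without any HCl, since the expelled isobutyl carbonate takes up the proton, while the low temperature and short contact time keep dipolar cycloaddition to the donor-substituted C=C bond of the vinylogous ester slow.

Step 2
Reactants: 4 ethyl 3-phenylisoxazole-5-carboxylate
Product: 7 3-phenyl-5-({[tri(propan-2-yl)silyl]oxy}ethynyl)isoxazole, via lithium dibromoenolate 5 (not isolated), via lithium ynolate 6 (not isolated)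
Conditions: CH2Br2, lithium 2,2,6,6-tetramethylpiperidide, THF, −78 °C; LiN(SiMe3)2, then n-BuLi, −78 → 0 °C; i-Pr3SiCl, −78 °C → rt
Reagents that add atoms: dibromomethane, BrCBr; chlorotri(propan-2-yl)silane, CC(C)[Si](Cl)(C(C)C)C(C)C
Why: This is a Kowalski ester homologation halted at the ynolate, in which LiCHBr2 adds to the ester, loss of ethoxide and deprotonation give dibromoenolate 5, bromine–lithium exchange triggers the 1,2-shift of the isoxazolyl group to ynolate 6, and the bulky silyl chloride traps 6 on oxygen; the isoxazole has no C3–H, and n-BuLi is kept near the amount the exchange needs so that C4 of the isoxazole is not lithiated.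

Step 3
Reactants: 3 6-(2-diazoacetyl)-2,2-dimethyl-2,3-dihydro-4H-pyran-4-one; 7 3-phenyl-5-({[tri(propan-2-yl)silyl]oxy}ethynyl)isoxazole
Product: 11 5-hydroxy-2,2-dimethyl-6-(3-phenylisoxazol-5-yl)-7-{[tri(propan-2-yl)silyl]oxy}chroman-4-one, via vinylketene 8 (not isolated), via 4-vinylcyclobutenone 9 (not isolated), via dienylketene 10 (not isolated)
Conditions: hν (405 nm LEDs), ClCH2CH2Cl, rt; then 80 °C
Reagents that add atoms: none
Why: Violet light should be absorbed only by the diazoketone (neither the isoxazole nor the pyranone enone absorbs near 405 nm), so N2 is lost and the pyranone C6 shifts to the diazo carbon (Wolff rearrangement), giving vinylketene 8 in which the former diazo carbon is the future C8 and the ketene carbon the future C5. The ynol ether then adds across the ketene C=C bond in a [2+2] cycloaddition, its isoxazole-bearing carbon bonding to C5 and its siloxy carbon to C8, to give cyclobutenone 9 (C5–C6 and C7–C8); at 80 °C 9 undergoes four-electron electrocyclic opening to dienylketene 10, whose thermal six-electron disrotatory electrocyclisation joins the ketene carbon to the pyranone α-carbon (C4a–C5) and, after enolisation, closes the benzene ring. The closest known reaction type is the photochemical-Wolff form of the Danheiser benzannulation of unsaturated diazoketones with trialkylsiloxyalkynes, which delivers resorcinol monosilyl ethers. No stereocentre is created: the racemic centre of 9 and the alkene geometry of 10 vanish on aromatisation, and because the ring opening is reversible only the isomer of 10 able to cyclise is drained. The one selectivity needed is the orientation of the [2+2] addition, secured by the oxygen donor of the ynol ether, which makes the isoxazole-bearing carbon the nucleophilic terminus and so places the isoxazole on C6 between the C5 hydroxyl and the C7 silyl ether; the six-electron closure has a single terminus, the α-carbon of the vinylogous ester. Phenol 11 forms only in the thermal stage, when no ketene is left to acylate it.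

Step 4
Reactants: 11 5-hydroxy-2,2-dimethyl-6-(3-phenylisoxazol-5-yl)-7-{[tri(propan-2-yl)silyl]oxy}chroman-4-one
Product: 13 5-hydroxy-7-methoxy-2,2-dimethyl-6-(3-phenylisoxazol-5-yl)chroman-4-one, via cesium phenoxide 12 (not isolated)
Conditions: CsF, MeI, DMF, rt
Reagents that add atoms: iodomethane, CI
Why: Fluoride cleaves the aryl silyl ether and the cesium phenoxide 12 so released undergoes Williamson O-methylation in the same pot, whereas the C5 hydroxyl, held in a hydrogen bond to the C4 carbonyl and not deprotonated when about one equivalent of CsF is used, should stay free.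

Step 5
Reactants: 13 5-hydroxy-7-methoxy-2,2-dimethyl-6-(3-phenylisoxazol-5-yl)chroman-4-one
Product: 15 7-methoxy-2,2-dimethyl-6-(3-phenylisoxazol-5-yl)-2H-chromen-5-ol, via chroman-4-ol 14 (not isolated)
Conditions: NaBH4, THF/MeOH, 0 °C → rt; then p-TsOH·H2O (cat.), toluene, 60 °C
Reagents that add atoms: none
Why: Borohydride reduction of the C4 ketone gives benzylic alcohol 14 as a racemate (its stereocentre is not controlled and is destroyed at once), and acid-catalysed E1 dehydration through a cation stabilised by the oxygens on C5, C7 and C8a should deliver the C3=C4 alkene, the isoxazole being inert to both reagents.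

Step 6
Reactants: 15 7-methoxy-2,2-dimethyl-6-(3-phenylisoxazol-5-yl)-2H-chromen-5-ol
Product: 17 1-(5-hydroxy-7-methoxy-2,2-dimethyl-2H-chromen-6-yl)-3-phenylpropane-1,3-dione (CNP0331858.0), via enaminone 16 (not isolated)
Conditions: Mo(CO)6, MeCN/H2O, 80 °C; then 1 M HCl, THF, 0 °C → rt
Reagents that add atoms: water, O
Why: Zerovalent molybdenum in Mo(CO)6 should cleave the weak N–O bond reductively to the Z-configured β-aminoenone 16 without touching the chromene alkene, and cold dilute aqueous acid hydrolyses this vinylogous amide to the 1,3-diketone (isoxazole as masked β-diketone), water-rich conditions being chosen so that hydrolysis outruns attack of the C5 hydroxyl that would lead to a flavone.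

Compound list

1 | 2,2-dimethyl-4-oxo-3,4-dihydro-2H-pyran-6-carboxylic acid | CC1(C)CC(=O)C=C(O1)C(=O)O | starting material
2 | 2,2-dimethyl-4-oxo-3,4-dihydro-2H-pyran-6-carboxylic (2-methylpropyl carbonic) anhydride | CC1(C)CC(=O)C=C(O1)C(=O)OC(=O)OCC(C)C | intermediate
3 | 6-(2-diazoacetyl)-2,2-dimethyl-2,3-dihydro-4H-pyran-4-one | CC1(C)CC(=O)C=C(O1)C(=O)C=[N+]=[N-] | intermediate
4 | ethyl 3-phenylisoxazole-5-carboxylate | CCOC(=O)c1cc(-c2ccccc2)no1 | starting material
5 | lithium 2,2-dibromo-1-(3-phenylisoxazol-5-yl)ethen-1-olate | [Li+].[O-]C(=C(Br)Br)c1cc(-c2ccccc2)no1 | intermediate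
6 | lithium 2-(3-phenylisoxazol-5-yl)ethyn-1-olate | [Li+].[O-]C#Cc1cc(-c2ccccc2)no1 | intermediate
7 | 3-phenyl-5-({[tri(propan-2-yl)silyl]oxy}ethynyl)isoxazole | CC(C)[Si](C(C)C)(C(C)C)OC#Cc1cc(-c2ccccc2)no1 | intermediate
8 | 2,2-dimethyl-6-(2-oxoethenyl)-2,3-dihydro-4H-pyran-4-one | CC1(C)CC(=O)C=C(O1)C=C=O | intermediate
9 | 4-(6,6-dimethyl-4-oxo-5,6-dihydro-4H-pyran-2-yl)-2-(3-phenylisoxazol-5-yl)-3-{[tri(propan-2-yl)silyl]oxy}cyclobut-2-en-1-one (racemic) | O=C1C(C2=CC(=O)CC(C)(C)O2)C(O[Si](C(C)C)(C(C)C)C(C)C)=C1c1cc(-c2ccccc2)no1 | intermediate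
10 | (3E)-4-(6,6-dimethyl-4-oxo-5,6-dihydro-4H-pyran-2-yl)-2-(3-phenylisoxazol-5-yl)-3-{[tri(propan-2-yl)silyl]oxy}buta-1,3-dien-1-one | O=C=C(c1cc(-c2ccccc2)no1)/C(O[Si](C(C)C)(C(C)C)C(C)C)=C\C1=CC(=O)CC(C)(C)O1 | intermediate
11 | 5-hydroxy-2,2-dimethyl-6-(3-phenylisoxazol-5-yl)-7-{[tri(propan-2-yl)silyl]oxy}chroman-4-one | CC1(C)CC(=O)c2c(O1)cc(O[Si](C(C)C)(C(C)C)C(C)C)c(-c3cc(-c4ccccc4)no3)c2O | intermediate
12 | cesium 5-hydroxy-2,2-dimethyl-4-oxo-6-(3-phenylisoxazol-5-yl)chroman-7-olate | CC1(C)CC(=O)c2c(O1)cc([O-])c(-c3cc(-c4ccccc4)no3)c2O.[Cs+] | intermediate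
13 | 5-hydroxy-7-methoxy-2,2-dimethyl-6-(3-phenylisoxazol-5-yl)chroman-4-one | CC1(C)CC(=O)c2c(O1)cc(OC)c(-c3cc(-c4ccccc4)no3)c2O | intermediate
14 | 7-methoxy-2,2-dimethyl-6-(3-phenylisoxazol-5-yl)chromane-4,5-diol (racemic) | CC1(C)CC(O)c2c(O1)cc(OC)c(-c3cc(-c4ccccc4)no3)c2O | intermediate
15 | 7-methoxy-2,2-dimethyl-6-(3-phenylisoxazol-5-yl)-2H-chromen-5-ol | COc1cc2c(c(O)c1-c1cc(-c3ccccc3)no1)C=CC(C)(C)O2 | intermediate
16 | (2Z)-3-amino-1-(5-hydroxy-7-methoxy-2,2-dimethyl-2H-chromen-6-yl)-3-phenylprop-2-en-1-one | COc1cc2c(c(O)c1C(=O)/C=C(\N)c1ccccc1)C=CC(C)(C)O2 | intermediate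
17 | 1-(5-hydroxy-7-methoxy-2,2-dimethyl-2H-chromen-6-yl)-3-phenylpropane-1,3-dione | COc1cc2c(c(O)c1C(=O)CC(=O)c1ccccc1)C=CC(C)(C)O2 | target

Total step count: 6. Longest linear sequence: 5 steps (step 1 or step 2, then steps 3 to 6).

Steps most likely to fail

Step 3. The cycloaddition of ketene 8 to an ynol ether that carries an electron-poor heteroaryl group may be slower than ketene dimerisation, and light may isomerise the isoxazole or degrade the product. The fallback sets out from 3 and 7 and comes back to the route at 11; it generates the ketene in the dark by dehydrochlorination. Irradiation of 3 alone in aqueous THF (Arndt–Eistert homologation) should give 2-(6,6-dimethyl-4-oxo-5,6-dihydro-4H-pyran-2-yl)acetic acid F1. Oxalyl chloride with catalytic DMF converts it into 2-(6,6-dimethyl-4-oxo-5,6-dihydro-4H-pyran-2-yl)acetyl chloride F2. Slow addition of F2 to 7 and i-Pr2NEt in toluene releases 8 at a low stationary concentration in the presence of excess alkyne, and heating then carries 9 through 10 to 11.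

Step 2. Lithiation of the isoxazole at C4 or addition of butyllithium to the ring may compete with bromine–lithium exchange, and part of the ynolate may be silylated on carbon. The fallback sets out from 4 and comes back at 7 through ynolate 6, using no alkyllithium. NaBH4 in EtOH reduces 4 to (3-phenylisoxazol-5-yl)methanol F3. MnO2 oxidises it to 3-phenylisoxazole-5-carbaldehyde F4. Bestmann–Ohira homologation (dimethyl (1-diazo-2-oxopropyl)phosphonate, K2CO3, MeOH) gives 5-ethynyl-3-phenylisoxazole F5. Deprotonation with LiN(SiMe3)2 and oxidation of the acetylide with t-BuOOLi gives 6, which i-Pr3SiOTf silylates on oxygen to 7.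

Step 6. Cyclisation of the C5 hydroxyl onto the protonated enaminone with loss of ammonia (flavone formation) may compete with hydrolysis, and the acid may hydrate or dimerise the chromene. The fallback sets out from 15 and comes back at 17, with the phenol masked during the acid stage and released under non-acidic conditions. t-BuMe2SiOTf and 2,6-lutidine give tert-butyl{[7-methoxy-2,2-dimethyl-6-(3-phenylisoxazol-5-yl)-2H-chromen-5-yl]oxy}dimethylsilane F6. Mo(CO)6 in wet MeCN gives (2Z)-3-amino-1-(5-{[tert-butyl(dimethyl)silyl]oxy}-7-methoxy-2,2-dimethyl-2H-chromen-6-yl)-3-phenylprop-2-en-1-one F7. Dilute aqueous HCl in THF hydrolyses it to 1-(5-{[tert-butyl(dimethyl)silyl]oxy}-7-methoxy-2,2-dimethyl-2H-chromen-6-yl)-3-phenylpropane-1,3-dione F8. Bu4NF buffered with AcOH in THF then removes the silyl group to give 17.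

Further compounds

F1 | step 3 | 2-(6,6-dimethyl-4-oxo-5,6-dihydro-4H-pyran-2-yl)acetic acid | CC1(C)CC(=O)C=C(O1)CC(=O)O
F2 | step 3 | 2-(6,6-dimethyl-4-oxo-5,6-dihydro-4H-pyran-2-yl)acetyl chloride | CC1(C)CC(=O)C=C(O1)CC(=O)Cl
F3 | step 2 | (3-phenylisoxazol-5-yl)methanol | OCc1cc(-c2ccccc2)no1
F4 | step 2 | 3-phenylisoxazole-5-carbaldehyde | O=Cc1cc(-c2ccccc2)no1
F5 | step 2 | 5-ethynyl-3-phenylisoxazole | C#Cc1cc(-c2ccccc2)no1
F6 | step 6 | tert-butyl{[7-methoxy-2,2-dimethyl-6-(3-phenylisoxazol-5-yl)-2H-chromen-5-yl]oxy}dimethylsilane | COc1cc2c(c(O[Si](C)(C)C(C)(C)C)c1-c1cc(-c3ccccc3)no1)C=CC(C)(C)O2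
F7 | step 6 | (2Z)-3-amino-1-(5-{[tert-butyl(dimethyl)silyl]oxy}-7-methoxy-2,2-dimethyl-2H-chromen-6-yl)-3-phenylprop-2-en-1-one | COc1cc2c(c(O[Si](C)(C)C(C)(C)C)c1C(=O)/C=C(\N)c1ccccc1)C=CC(C)(C)O2
F8 | step 6 | 1-(5-{[tert-butyl(dimethyl)silyl]oxy}-7-methoxy-2,2-dimethyl-2H-chromen-6-yl)-3-phenylpropane-1,3-dione | COc1cc2c(c(O[Si](C)(C)C(C)(C)C)c1C(=O)CC(=O)c1ccccc1)C=CC(C)(C)O2
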